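Atom labels are the heavy atoms of the target SMILES in written order. The plan rests on ring C (C16, C17, C19, C20, C24, C23). It is a masked 4,4-dimethylcyclohexenone: C23 bears the CH2O carbon C22, the α′ carbon C16 bears the CH2O carbon C15, and O21 sits on the former β carbon C20. Rings C and D therefore come from achiral 4,4-dimethylcyclohexa-2,5-dienone, a hydroxymethyl anion equivalent and formaldehyde.
Endgame: the C3 acid comes from a primary alcohol. Rings A and B form together in an intramolecular Diels–Alder reaction (C9–C10, C6–C11) of the C15–O14 acrylate with the 8E,6Z diene C9=C8–C7=C6, which is grown from the second C16 arm. C2 comes from (S)-3-bromo-2-methylpropan-1-ol.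
Ring D: Tamao–Fleming oxidation unmasks C22–OH, and O21 adds to C20 by oxa-Michael reaction. Before that a second formaldehyde makes C16 quaternary, and the bicycle then tells the equatorial arm (C15) from the axial arm (C9).
C22–C23 and C16–C15 are made in one flask by copper-catalysed desymmetrising conjugate addition followed by a formaldehyde aldol.
Ring order: C (present in the dienone), then D, then A and B at once.

Key step: step 3

Assumption: a first screen fixes which enantiomer of the phosphoramidite delivers the 5S conjugate adduct, and the route is written for it.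

Step 1
Reactants: 1 4,4-dimethylcyclohex-2-en-1-one
Product: 2 4,4-dimethylcyclohexa-2,5-dien-1-one
Conditions: 2-iodoxybenzoic acid (IBX, 1.5 equiv), DMSO, 80 °C
Reagents that add atoms: none
Why: IBX dehydrogenation of a ketone through its enol can only desaturate the C5–C6 methylene pair because C4 is quaternary, which gives the achiral cross-conjugated dienone without creating a stereocentre.

Step 2
Reactants: 3 (chloromethyl)(isopropoxy)dimethylsilane
Product: 4 {[isopropoxy(dimethyl)silyl]methyl}magnesium chloride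
Conditions: Mg turnings, BrCH2CH2Br (cat.), Et2O, reflux
Reagents that add atoms: magnesium, [Mg]
Why: Grignard formation from an α-silyl alkyl chloride is reliable, and the bulky isopropoxy group keeps the reagent from attacking its own silicon centre.

Step 3
Reactants: 2 4,4-dimethylcyclohexa-2,5-dien-1-one; 4 {[isopropoxy(dimethyl)silyl]methyl}magnesium chloride; 5 formaldehyde (monomer, cracked from paraformaldehyde)
Product: 7 (5S,6R)-6-(hydroxymethyl)-5-{[isopropoxy(dimethyl)silyl]methyl}-4,4-dimethylcyclohex-2-en-1-one, via magnesium enolate 6 (not isolated)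
Conditions: CuBr·SMe2 (5 mol %), binaphthol bis(1-phenylethyl)amine phosphoramidite (10 mol %; the diastereomer whose binaphthyl axis has the opposite descriptor to both 1-phenylethyl centres, used in the handedness that delivers the S-configured enolate 6), Et2O, −78 °C, slow addition of 4 (1.1 equiv); then 5 in THF (5 equiv), −78 °C; aq NH4Cl
Reagents that add atoms: none
Why: The ligated monovalent copper silylmethyl species, formed by transmetalation from 4, binds one enone of 2, adds oxidatively at the β carbon C23 to give a trivalent copper intermediate and forms C22–C23 by reductive elimination, which releases the cross-conjugated chloromagnesium dienolate 6; its only nucleophilic carbon, C16, then adds to formaldehyde to form C16–C15. The closest known reaction type is the tandem copper-catalysed asymmetric conjugate addition–aldol (three-component) coupling of cyclic enones, in its desymmetrising form on 4,4-disubstituted cyclohexadienones, combined with the established use of this silylmethyl Grignard reagent as a hydroxymethyl anion equivalent in copper-catalysed 1,4-addition. No ring is closed; two skeletal bonds are made. C23 (S in 7, the same spatial arrangement as R in the target) is controlled by the chiral ligand, which selects one of the enantiotopic enone faces of the C2v-symmetric dienone. C16 (R in 7) is controlled by the substrate, formaldehyde arriving anti to the new pseudoaxial C22 substituent to give the trans product, and this centre is erased in step 4. The step needs 1,4- over 1,2-addition (secured by copper), single addition (the enolate charge switches off the surviving C19=C20 enone until the quench and 4 is kept near one equivalent) and a regiodefined enolate (C24 is quaternary, so 6 cannot equilibrate or react at a γ position).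

Step 4
Reactants: 7 (5S,6R)-6-(hydroxymethyl)-5-{[isopropoxy(dimethyl)silyl]methyl}-4,4-dimethylcyclohex-2-en-1-one; 5 formaldehyde
Product: 8 (5R)-6,6-bis(hydroxymethyl)-5-{[isopropoxy(dimethyl)silyl]methyl}-4,4-dimethylcyclohex-2-en-1-one
Conditions: LiN(iPr)2 (LDA, 2.3 equiv), THF, −78 to −40 °C; 5 in THF, −78 °C; aq NH4Cl
Reagents that add atoms: none
Why: This is an aldol hydroxymethylation of the alkoxide–dienolate dianion, in which C16–H is the only enolisable position (C19 is vinylic, C24 quaternary), the β-alkoxide cannot leave so E1cB loss is suppressed, and the two identical arms make C16 non-stereogenic so that the face of attack does not matter.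

Step 5
Reactants: 8 (5R)-6,6-bis(hydroxymethyl)-5-{[isopropoxy(dimethyl)silyl]methyl}-4,4-dimethylcyclohex-2-en-1-one
Product: 9 (5R)-5,6,6-tris(hydroxymethyl)-4,4-dimethylcyclohex-2-en-1-one
Conditions: KF, KHCO3, 30% aq H2O2, THF/MeOH (1:1), rt
Reagents that add atoms: hydrogen peroxide, OO
Why: In the Tamao–Fleming oxidation the fluoride-activated alkoxysilane takes up peroxide and C22 migrates from silicon to oxygen without touching C23, while bicarbonate-buffered peroxide is too weak a nucleophile to epoxidise an enone whose β carbon C20 is neopentyl.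

Step 6
Reactants: 9 (5R)-5,6,6-tris(hydroxymethyl)-4,4-dimethylcyclohex-2-en-1-one
Product: 10 (1R,5R)-2,2-bis(hydroxymethyl)-8,8-dimethyl-6-oxabicyclo[3.2.1]octan-3-one
Conditions: DBU (0.2 equiv), CH2Cl2, rt
Reagents that add atoms: none
Why: In this intramolecular oxa-Michael addition (5-exo-trig) only the C22 hydroxyl, axial on C23, reaches C20 on the same face, so C23 fixes C20 as R, and reversibility funnels the material to the chair-shaped bicycle rather than to strained ethers from the C16 arms.

Step 7
Reactants: 10 (1R,5R)-2,2-bis(hydroxymethyl)-8,8-dimethyl-6-oxabicyclo[3.2.1]octan-3-one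
Product: 11 (1R,2R,5R)-2-{[(tert-butyldimethylsilyl)oxy]methyl}-2-(hydroxymethyl)-8,8-dimethyl-6-oxabicyclo[3.2.1]octan-3-one (silyl ether on the equatorial arm C15, cis to C22)
Conditions: TBSCl (1.05 equiv), imidazole, CH2Cl2, −20 to 0 °C
Reagents that add atoms: tert-butyldimethylsilyl chloride, CC(C)(C)[Si](C)(C)Cl
Why: In this sterically controlled monosilylation the equatorial arm is open while the axial arm is syn-axial to one C24 methyl, so the bulky chlorosilane should take the equatorial hydroxyl, which turns C16 into a stereocentre with the target arrangement.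

Step 8
Reactants: 11 (1R,2R,5R)-2-{[(tert-butyldimethylsilyl)oxy]methyl}-2-(hydroxymethyl)-8,8-dimethyl-6-oxabicyclo[3.2.1]octan-3-one
Product: 12 (1R,2S,5R)-2-{[(tert-butyldimethylsilyl)oxy]methyl}-8,8-dimethyl-3-oxo-6-oxabicyclo[3.2.1]octane-2-carbaldehyde
Conditions: Dess–Martin periodinane (1.3 equiv), CH2Cl2, rt
Reagents that add atoms: none
Why: The Dess–Martin oxidation converts the remaining neopentyl alcohol into the C9 aldehyde under neutral conditions, and the quaternary C16 between the two carbonyl groups excludes enolisation or epimerisation.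

Step 9
Reactants: 12 (1R,2S,5R)-2-{[(tert-butyldimethylsilyl)oxy]methyl}-8,8-dimethyl-3-oxo-6-oxabicyclo[3.2.1]octane-2-carbaldehyde
Product: 13 (2E)-3-[(1R,2S,5R)-2-{[(tert-butyldimethylsilyl)oxy]methyl}-8,8-dimethyl-3-oxo-6-oxabicyclo[3.2.1]octan-2-yl]prop-2-enal
Conditions: Ph3P=CHCHO (1.5 equiv), toluene, 90 °C
Reagents that add atoms: (triphenylphosphoranylidene)acetaldehyde, O=CC=P(c1ccccc1)(c1ccccc1)c1ccccc1
Why: The Wittig olefination with a stabilised ylide reacts only at the aldehyde, not at the hindered C17 ketone, gives the E C9=C8 alkene, and needs no base that could open ring D by retro-oxa-Michael reaction.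

Step 10
Reactants: 14 (S)-3-bromo-2-methylpropan-1-ol
Product: 15 (S)-{[(3-bromo-2-methylpropyl)oxy]methyl}benzene
Conditions: BnOC(=NH)CCl3 (1.2 equiv), TfOH (cat.), CH2Cl2/cyclohexane, 0 °C to rt
Reagents that add atoms: benzyl 2,2,2-trichloroacetimidate, N=C(OCc1ccccc1)C(Cl)(Cl)Cl
Why: Acid-catalysed benzylation with the trichloroacetimidate avoids an alkoxide, which would close an oxetane or eliminate HBr, and leaves the chiral-pool centre C2 untouched.

Step 11
Reactants: 15 (S)-{[(3-bromo-2-methylpropyl)oxy]methyl}benzene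
Product: 16 [(2S)-3-(benzyloxy)-2-methylpropyl]triphenylphosphonium bromide
Conditions: PPh3 (1.5 equiv), toluene, 110 °C
Reagents that add atoms: triphenylphosphine, c1ccc(cc1)P(c1ccccc1)c1ccccc1
Why: SN2 quaternisation of triphenylphosphine by the primary bromide gives the salt, which precipitates from toluene, with C2 as a spectator.

Step 12
Reactants: 13 (2E)-3-[(1R,2S,5R)-2-{[(tert-butyldimethylsilyl)oxy]methyl}-8,8-dimethyl-3-oxo-6-oxabicyclo[3.2.1]octan-2-yl]prop-2-enal; 16 [(2S)-3-(benzyloxy)-2-methylpropyl]triphenylphosphonium bromide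
Product: 18 (1R,2S,5R)-2-[(1E,3Z,5R)-6-(benzyloxy)-5-methylhexa-1,3-dien-1-yl]-2-{[(tert-butyldimethylsilyl)oxy]methyl}-8,8-dimethyl-6-oxabicyclo[3.2.1]octan-3-one, via phosphonium ylide 17 (not isolated)
Conditions: 16 (1.3 equiv), NaN(SiMe3)2 (1.2 equiv), THF, 0 °C; then 13, −78 °C to rt
Reagents that add atoms: none
Why: The lithium-salt-free Wittig olefination of a non-stabilised ylide with an enal is kinetically Z-selective at the new C7=C6 bond and leaves the E C9=C8 bond alone, the aldehyde reacts at −78 °C far faster than the neopentyl C17 ketone, and keeping the base below the amount of salt avoids enolisation toward C19.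

Step 13
Reactants: 18 (1R,2S,5R)-2-[(1E,3Z,5R)-6-(benzyloxy)-5-methylhexa-1,3-dien-1-yl]-2-{[(tert-butyldimethylsilyl)oxy]methyl}-8,8-dimethyl-6-oxabicyclo[3.2.1]octan-3-one
Product: 19 (1R,2S,5R)-2-[(1E,3Z,5R)-6-(benzyloxy)-5-methylhexa-1,3-dien-1-yl]-2-(hydroxymethyl)-8,8-dimethyl-6-oxabicyclo[3.2.1]octan-3-one
Conditions: HF·pyridine, THF/pyridine, 0 °C to rt
Reagents that add atoms: none
Why: Fluoride-mediated desilylation under mildly acidic conditions removes the only silyl ether without touching the benzyl ether, isomerising the diene or provoking the retro-aldol loss of the C15 arm that a basic fluoride source could cause.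

Step 14
Reactants: 19 (1R,2S,5R)-2-[(1E,3Z,5R)-6-(benzyloxy)-5-methylhexa-1,3-dien-1-yl]-2-(hydroxymethyl)-8,8-dimethyl-6-oxabicyclo[3.2.1]octan-3-one
Product: 20 {(1R,2S,5R)-2-[(1E,3Z,5R)-6-(benzyloxy)-5-methylhexa-1,3-dien-1-yl]-8,8-dimethyl-3-oxo-6-oxabicyclo[3.2.1]octan-2-yl}methyl prop-2-enoate
Conditions: acryloyl chloride (1.5 equiv), Et3N, CH2Cl2, −20 to 0 °C
Reagents that add atoms: acryloyl chloride, C=CC(=O)Cl
Why: Acylation of the neopentyl primary alcohol with an acid chloride and a tertiary amine at low temperature installs the dienophile C10=C11 with its carbonyl C12 on O14.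

Step 15
Reactants: 20 {(1R,2S,5R)-2-[(1E,3Z,5R)-6-(benzyloxy)-5-methylhexa-1,3-dien-1-yl]-8,8-dimethyl-3-oxo-6-oxabicyclo[3.2.1]octan-2-yl}methyl prop-2-enoate
Product: 21 cis-fused cyclohexene spiro-δ-lactone with rings A–D complete, C7=C8 alkene and C3 benzyl ether (target numbering 2R,6S,9R,10S,16S,20R,23R)
Conditions: BHT (cat.), toluene (0.005 M), 170 °C, sealed tube
Reagents that add atoms: none
Why: This is a thermal intramolecular Diels–Alder reaction of a hexa-3,5-dienyl acrylate, helped by the geminal placement of diene and dienophile on quaternary C16, in which suprafacial addition turns the 8E,6Z geometry into the trans C9/C6 relationship, the endo position of the tether carbonyl C12 gives the cis C9–H/C10–H fusion, and the diene face is expected to be chosen by C16 because closure on the C23 flank keeps O14 and the ester dipole away from the C17=O18 dipole while the small vinylic C9–H points under ring C.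

Step 16
Reactants: 21 cis-fused cyclohexene spiro-δ-lactone benzyl ether
Product: 22 saturated tetracyclic primary alcohol (target skeleton with C3H2OH; 2R,6R,9R,10S,16S,20R,23R)
Conditions: H2 (1 atm), Pd/C (10 wt %), EtOH, rt
Reagents that add atoms: none
Why: Heterogeneous hydrogenation saturates the disubstituted C7=C8 alkene without creating a stereocentre, and the same catalyst hydrogenolyses the benzyl ether, while the hindered ketone, the lactone and the cyclic ether are inert.

Step 17
Reactants: 22 saturated tetracyclic primary alcohol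
Product: 23 CNP0152427.2 (2R,6R,9R,10S,16S,20R,23R)
Conditions: TEMPO (0.2 equiv), PhI(OAc)2 (2.5 equiv), MeCN/H2O (1:1), rt
Reagents that add atoms: water, O
Why: The oxoammonium-mediated oxidation takes the primary alcohol through the aldehyde hydrate to the acid at near-neutral pH, so that neither C2 nor the lactone α carbon C10 epimerises and ring D does not open.

Compound list
1 | 4,4-dimethylcyclohex-2-en-1-one | CC1(C)CCC(=O)C=C1 | starting material
2 | 4,4-dimethylcyclohexa-2,5-dien-1-one | CC1(C)C=CC(=O)C=C1 | intermediate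
3 | (chloromethyl)(isopropoxy)dimethylsilane | CC(C)O[Si](C)(C)CCl | starting material
4 | {[isopropoxy(dimethyl)silyl]methyl}magnesium chloride | CC(C)O[Si](C)(C)C[Mg]Cl | intermediate
5 | formaldehyde | C=O | starting material
6 | chloromagnesium (5S)-5-{[isopropoxy(dimethyl)silyl]methyl}-4,4-dimethylcyclohexa-1,5-dien-1-olate (C16=C17 enolate) | Cl[Mg]OC1=C[C@H](C[Si](C)(C)OC(C)C)C(C)(C)C=C1 | intermediate
7 | (5S,6R)-6-(hydroxymethyl)-5-{[isopropoxy(dimethyl)silyl]methyl}-4,4-dimethylcyclohex-2-en-1-one | OC[C@@H]1C(=O)C=CC(C)(C)[C@H]1C[Si](C)(C)OC(C)C | intermediate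
8 | (5R)-6,6-bis(hydroxymethyl)-5-{[isopropoxy(dimethyl)silyl]methyl}-4,4-dimethylcyclohex-2-en-1-one | OCC1(CO)C(=O)C=CC(C)(C)[C@H]1C[Si](C)(C)OC(C)C | intermediate
9 | (5R)-5,6,6-tris(hydroxymethyl)-4,4-dimethylcyclohex-2-en-1-one | OCC1(CO)C(=O)C=CC(C)(C)[C@H]1CO | intermediate
10 | (1R,5R)-2,2-bis(hydroxymethyl)-8,8-dimethyl-6-oxabicyclo[3.2.1]octan-3-one | OCC1(CO)C(=O)C[C@H]2OC[C@@H]1C2(C)C | intermediate
11 | (1R,2R,5R)-2-{[(tert-butyldimethylsilyl)oxy]methyl}-2-(hydroxymethyl)-8,8-dimethyl-6-oxabicyclo[3.2.1]octan-3-one | CC(C)(C)[Si](C)(C)OC[C@@]1(CO)C(=O)C[C@H]2OC[C@@H]1C2(C)C | intermediate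
12 | (1R,2S,5R)-2-{[(tert-butyldimethylsilyl)oxy]methyl}-8,8-dimethyl-3-oxo-6-oxabicyclo[3.2.1]octane-2-carbaldehyde | CC(C)(C)[Si](C)(C)OC[C@@]1(C=O)C(=O)C[C@H]2OC[C@@H]1C2(C)C | intermediate
13 | (2E)-3-[(1R,2S,5R)-2-{[(tert-butyldimethylsilyl)oxy]methyl}-8,8-dimethyl-3-oxo-6-oxabicyclo[3.2.1]octan-2-yl]prop-2-enal | CC(C)(C)[Si](C)(C)OC[C@@]1(/C=C/C=O)C(=O)C[C@H]2OC[C@@H]1C2(C)C | intermediate
14 | (S)-3-bromo-2-methylpropan-1-ol | C[C@@H](CO)CBr | starting material
15 | (S)-{[(3-bromo-2-methylpropyl)oxy]methyl}benzene | C[C@@H](COCc1ccccc1)CBr | intermediate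
16 | [(2S)-3-(benzyloxy)-2-methylpropyl]triphenylphosphonium bromide | C[C@@H](COCc1ccccc1)C[P+](c1ccccc1)(c1ccccc1)c1ccccc1.[Br-] | intermediate
17 | [(2S)-3-(benzyloxy)-2-methylpropylidene]triphenylphosphorane | C[C@@H](COCc1ccccc1)C=P(c1ccccc1)(c1ccccc1)c1ccccc1 | intermediate
18 | (1R,2S,5R)-2-[(1E,3Z,5R)-6-(benzyloxy)-5-methylhexa-1,3-dien-1-yl]-2-{[(tert-butyldimethylsilyl)oxy]methyl}-8,8-dimethyl-6-oxabicyclo[3.2.1]octan-3-one | CC(C)(C)[Si](C)(C)OC[C@@]1(/C=C/C=C\[C@@H](C)COCc3ccccc3)C(=O)C[C@H]2OC[C@@H]1C2(C)C | intermediate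
19 | (1R,2S,5R)-2-[(1E,3Z,5R)-6-(benzyloxy)-5-methylhexa-1,3-dien-1-yl]-2-(hydroxymethyl)-8,8-dimethyl-6-oxabicyclo[3.2.1]octan-3-one | OC[C@@]1(/C=C/C=C\[C@@H](C)COCc3ccccc3)C(=O)C[C@H]2OC[C@@H]1C2(C)C | intermediate
20 | {(1R,2S,5R)-2-[(1E,3Z,5R)-6-(benzyloxy)-5-methylhexa-1,3-dien-1-yl]-8,8-dimethyl-3-oxo-6-oxabicyclo[3.2.1]octan-2-yl}methyl prop-2-enoate | C=CC(=O)OC[C@@]1(/C=C/C=C\[C@@H](C)COCc3ccccc3)C(=O)C[C@H]2OC[C@@H]1C2(C)C | intermediate
21 | Diels–Alder adduct, cis-fused C7=C8 cyclohexene spiro-δ-lactone, C3 benzyl ether (2R,6S,9R,10S,16S,20R,23R) | C[C@@H](COCc3ccccc3)[C@@H]1C=C[C@@H]2[C@H](C1)C(=O)OC[C@]21C(=O)C[C@H]2OC[C@@H]1C2(C)C | intermediate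
22 | saturated tetracyclic primary alcohol (2R,6R,9R,10S,16S,20R,23R) | C[C@@H](CO)[C@@H]1CC[C@@H]2[C@H](C1)C(=O)OC[C@]21C(=O)C[C@H]2OC[C@@H]1C2(C)C | intermediate
23 | CNP0152427.2 | C[C@@H](C(=O)O)[C@@H]1CC[C@@H]2[C@H](C1)C(=O)OC[C@]21C(=O)C[C@H]2OC[C@@H]1C2(C)C | target

Total step count: 17.
Longest linear sequence: 14 steps (steps 1, 3–9 and 12–17, from 1).

Steps most likely to fail

**Step 15.**
- What may go wrong:
  - The inward-pointing C2 substituent of the Z alkene raises the barrier of the s-cis diene. A [1,5]-hydrogen migration from C2 to C9, or Z-to-E isomerisation, may then outrun the cycloaddition.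
  - Steric pressure of the axial C24 methyl on the inward-pointing diene hydrogens may erode or reverse the facial selection.
  - The cis lactone is at least the thermodynamic C10 epimer, because a trans fusion would force C8 under ring C.
- Fallback, setting out from 13 and 15 and returning at 22. The Z alkene is replaced by an electron-rich diene with an outward C2 chain, and C6 is corrected by equilibration next to a temporary C7 ketone.
  - Mg in THF converts 15 into the Grignard reagent [(2S)-3-(benzyloxy)-2-methylpropyl]magnesium bromide F1. It adds at −78 °C to the aldehyde of 13 to give the C7 allylic alcohol (both C7 epimers) F2.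
  - Dess–Martin oxidation gives the E-enone F3, HF·pyridine gives the hydroxy enone F4, and acryloyl chloride/Et3N gives the enone acrylate F5.
  - TBSOTf/Et3N converts the enone into the 8E,6Z 2-silyloxy diene F6. It has no inward substituent, and its donor lies para to C10.
  - The intramolecular Diels–Alder reaction should then run near 110 °C in toluene to give the C6-epimeric silyl enol ether adduct F7.
  - Aqueous HF in MeCN frees the ketone, and catalytic DBU equilibrates C6 to give the equatorial C7 ketone F8. An axial C2 chain would be syn-axial to C12.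
  - The less hindered C7 ketone condenses with TsNHNH2 to give the tosylhydrazone F9. Catecholborane followed by NaOAc·3H2O reduces it to the saturated benzyl ether F10.
  - Hydrogenolysis (H2, Pd/C) gives 22.

**Step 3.**
- What may go wrong: uncatalysed Grignard addition may erode the selection between the enantiotopic enone faces. Capture of the magnesium enolate by polymerising formaldehyde may be incomplete or be followed by dehydration.
- Fallback, setting out from 2 and 4 and returning at 7. The two bond formations are separated.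
  - The same copper/ligand system is run in the presence of Me3SiCl, which accelerates the catalysed pathway.
  - Me3SiCl also silylates 6 as it forms, to give the isolable trimethylsilyl dienol ether F11.
  - A separate Mukaiyama aldol reaction with 37% aqueous 5 under Yb(OTf)3 catalysis in THF then gives 7, with C15 again entering anti to C22.

**Step 7.**
- What may go wrong: discrimination between the two neopentyl hydroxyl groups may be insufficient, leading to silylation of the axial arm or of both arms.
- Fallback, setting out from 7 and returning at 11. The arms are told apart by the order of their introduction instead of by sterics.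
  - The dianion of 7 (LiN(iPr)2, 2.2 equiv, THF, −78 °C) is alkylated on carbon with benzyl chloromethyl ether.
  - The electrophile enters anti to C22, so the new arm C9 ends trans and the old arm C15 cis to C22, giving the benzyloxymethyl hydroxymethyl enone F12.
  - TBSCl/imidazole gives the silyl ether F13, Tamao–Fleming oxidation gives the C22 alcohol F14, and catalytic DBU gives the bicyclic benzyl ether F15.
  - Hydrogenolysis (H2, Pd/C) frees the axial arm and gives 11.

Further compounds
F1 | step 15 | [(2S)-3-(benzyloxy)-2-methylpropyl]magnesium bromide | C[C@@H](COCc1ccccc1)C[Mg]Br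
F2 | step 15 | (1R,2S,5R)-2-[(1E,5R)-6-(benzyloxy)-3-hydroxy-5-methylhex-1-en-1-yl]-2-{[(tert-butyldimethylsilyl)oxy]methyl}-8,8-dimethyl-6-oxabicyclo[3.2.1]octan-3-one (C7 epimers) | CC(C)(C)[Si](C)(C)OC[C@@]1(/C=C/C(O)C[C@@H](C)COCc3ccccc3)C(=O)C[C@H]2OC[C@@H]1C2(C)C
F3 | step 15 | (1R,2S,5R)-2-[(1E,5R)-6-(benzyloxy)-5-methyl-3-oxohex-1-en-1-yl]-2-{[(tert-butyldimethylsilyl)oxy]methyl}-8,8-dimethyl-6-oxabicyclo[3.2.1]octan-3-one | CC(C)(C)[Si](C)(C)OC[C@@]1(/C=C/C(=O)C[C@@H](C)COCc3ccccc3)C(=O)C[C@H]2OC[C@@H]1C2(C)C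
F4 | step 15 | (1R,2S,5R)-2-[(1E,5R)-6-(benzyloxy)-5-methyl-3-oxohex-1-en-1-yl]-2-(hydroxymethyl)-8,8-dimethyl-6-oxabicyclo[3.2.1]octan-3-one | OC[C@@]1(/C=C/C(=O)C[C@@H](C)COCc3ccccc3)C(=O)C[C@H]2OC[C@@H]1C2(C)C
F5 | step 15 | {(1R,2S,5R)-2-[(1E,5R)-6-(benzyloxy)-5-methyl-3-oxohex-1-en-1-yl]-8,8-dimethyl-3-oxo-6-oxabicyclo[3.2.1]octan-2-yl}methyl prop-2-enoate | C=CC(=O)OC[C@@]1(/C=C/C(=O)C[C@@H](C)COCc3ccccc3)C(=O)C[C@H]2OC[C@@H]1C2(C)C
F6 | step 15 | {(1R,2S,5R)-2-[(1E,3Z,5R)-6-(benzyloxy)-3-[(tert-butyldimethylsilyl)oxy]-5-methylhexa-1,3-dien-1-yl]-8,8-dimethyl-3-oxo-6-oxabicyclo[3.2.1]octan-2-yl}methyl prop-2-enoate | C=CC(=O)OC[C@@]1(/C=C/C(O[Si](C)(C)C(C)(C)C)=C/[C@@H](C)COCc3ccccc3)C(=O)C[C@H]2OC[C@@H]1C2(C)C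
F7 | step 15 | cis-fused adduct with C7(OTBS)=C8 silyl enol ether, C6 epimeric to the target series | C[C@@H](COCc3ccccc3)[C@H]1C(O[Si](C)(C)C(C)(C)C)=C[C@@H]2[C@H](C1)C(=O)OC[C@]21C(=O)C[C@H]2OC[C@@H]1C2(C)C
F8 | step 15 | C7 ketone of the saturated benzyl ether, C2 chain equatorial on C6 (6R) | C[C@@H](COCc3ccccc3)[C@@H]1C(=O)C[C@@H]2[C@H](C1)C(=O)OC[C@]21C(=O)C[C@H]2OC[C@@H]1C2(C)C
F9 | step 15 | C7 tosylhydrazone of F8 | C[C@@H](COCc3ccccc3)[C@@H]1C(=NNS(=O)(=O)c3ccc(C)cc3)C[C@@H]2[C@H](C1)C(=O)OC[C@]21C(=O)C[C@H]2OC[C@@H]1C2(C)C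
F10 | step 15 | saturated tetracyclic benzyl ether (O-benzyl 22) | C[C@@H](COCc3ccccc3)[C@@H]1CC[C@@H]2[C@H](C1)C(=O)OC[C@]21C(=O)C[C@H]2OC[C@@H]1C2(C)C
F11 | step 3 | (5S)-5-{[isopropoxy(dimethyl)silyl]methyl}-4,4-dimethyl-1-[(trimethylsilyl)oxy]cyclohexa-1,5-diene (C16=C17 enol ether) | C[Si](C)(C)OC1=C[C@H](C[Si](C)(C)OC(C)C)C(C)(C)C=C1
F12 | step 7 | (5R,6S)-6-[(benzyloxy)methyl]-6-(hydroxymethyl)-5-{[isopropoxy(dimethyl)silyl]methyl}-4,4-dimethylcyclohex-2-en-1-one | OC[C@@]1(COCc2ccccc2)C(=O)C=CC(C)(C)[C@H]1C[Si](C)(C)OC(C)C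
F13 | step 7 | (5R,6R)-6-[(benzyloxy)methyl]-6-{[(tert-butyldimethylsilyl)oxy]methyl}-5-{[isopropoxy(dimethyl)silyl]methyl}-4,4-dimethylcyclohex-2-en-1-one | CC(C)(C)[Si](C)(C)OC[C@@]1(COCc2ccccc2)C(=O)C=CC(C)(C)[C@H]1C[Si](C)(C)OC(C)C
F14 | step 7 | (5R,6R)-6-[(benzyloxy)methyl]-6-{[(tert-butyldimethylsilyl)oxy]methyl}-5-(hydroxymethyl)-4,4-dimethylcyclohex-2-en-1-one | CC(C)(C)[Si](C)(C)OC[C@@]1(COCc2ccccc2)C(=O)C=CC(C)(C)[C@H]1CO
F15 | step 7 | (1R,2R,5R)-2-[(benzyloxy)methyl]-2-{[(tert-butyldimethylsilyl)oxy]methyl}-8,8-dimethyl-6-oxabicyclo[3.2.1]octan-3-one | CC(C)(C)[Si](C)(C)OC[C@@]1(COCc3ccccc3)C(=O)C[C@H]2OC[C@@H]1C2(C)C
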